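**Retrosynthetic overview**

- The target is a tetramer (units A, B, C, D). Units A, B and D are taken from (+)-catechin and (−)-epicatechin; unit C is built in the flask.
- Last disconnections: global deprotection, then the C4(unit C)–C8(unit D) bond, made from a C4 cation of unit C and benzylated epicatechin.
- Key disconnection: the pyran ring of unit C is opened across O1–C2 and C3–C4 into an o-quinone methide and a (Z)-2-arylvinyl acetate. The enabling feature is that O1 sits on ring-A carbon C8a, ortho to C4a, which carries benzylic C4, so O1–C8a–C4a–C4 is a masked 1-oxadiene. C2 bears the electron-rich catechol ring, so C2=C3 is a polarised styrene, and C4 can enter at the aldehyde oxidation level because it must later ionise.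
- The salicylaldehyde precursor comes from an A–B dimer (C4 thioether on unit B) and symmetric 4-benzyloxy-2,6-dihydroxybenzaldehyde. The A–B dimer comes from two orthogonally activated monomers, with bromine caps at C8 steering the coupling to C6.
- Ring order: all rings of units A, B and D and all arenes arrive preformed; the only ring made is the pyran ring of unit C, closed last in the key step.

Key step: step 16

Remark: C4 of unit C in the key-step product may form as either epimer; both ionise to the same cation in step 17, so this centre (and the methide geometry of the quinone methide) is left undefined in the SMILES.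
Remark: the enantiomer of the phosphoric acid in step 16 is whichever one proves matched to the (2R,3R) outcome.

**Route**

Step 1
Reactants: 1 (+)-catechin
Product: 2 5,7,3',4'-tetra-O-benzyl-(+)-catechin
Conditions: BnBr (4.4 equiv), K2CO3, DMF, 0 °C to rt
Reagents that add atoms: benzyl bromide, BrCc1ccccc1
Why: Williamson ether synthesis on the four phenols, the secondary 3-OH not being deprotonated by carbonate and no stereocentre being touched.

Step 2
Reactants: 2 5,7,3',4'-tetra-O-benzyl-(+)-catechin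
Product: 3 8-bromo-5,7,3',4'-tetra-O-benzyl-(+)-catechin
Conditions: NBS (1.0 equiv), CH2Cl2, −78 °C to 0 °C
Reagents that add atoms: N-bromosuccinimide, O=C1CCC(=O)N1Br
Why: electrophilic aromatic bromination should go to C8, the more nucleophilic free position of ring A, and the bromine then caps C8 against self-condensation until the final hydrogenolysis.

Step 3
Reactants: 3 8-bromo-5,7,3',4'-tetra-O-benzyl-(+)-catechin
Product: 4 8-bromo-4β-(2-ethoxyethoxy)-5,7,3',4'-tetra-O-benzyl-(+)-catechin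
Conditions: DDQ (2 equiv), 2-ethoxyethanol (5 equiv), CH2Cl2, rt
Reagents that add atoms: 2-ethoxyethanol, CCOCCO
Why: DDQ benzylic oxidation (hydride abstraction at C4, activated by the ring-A oxygens) with capture of the cation by the alcohol, expected on the β-face; this ether centre is erased in step 10.

Step 4
Reactants: 4 8-bromo-4β-(2-ethoxyethoxy)-5,7,3',4'-tetra-O-benzyl-(+)-catechin
Product: 5 3-O-acetyl-8-bromo-4β-(2-ethoxyethoxy)-5,7,3',4'-tetra-O-benzyl-(+)-catechin
Conditions: Ac2O, pyridine, DMAP (cat.), rt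
Reagents that add atoms: acetic anhydride, CC(=O)OC(C)=O
Why: acylation of the secondary alcohol, giving the 3-acetate that will act as participating group in step 10.

Step 5
Reactants: 6 (−)-epicatechin
Product: 7 5,7,3',4'-tetra-O-benzyl-(−)-epicatechin
Conditions: BnBr (4.4 equiv), K2CO3, DMF, 0 °C to rt
Reagents that add atoms: benzyl bromide, BrCc1ccccc1
Why: Williamson ether synthesis on the phenols, run at or below room temperature so that base-induced epimerisation at C2 is avoided.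

Step 6
Reactants: 7 5,7,3',4'-tetra-O-benzyl-(−)-epicatechin
Product: 8 8-bromo-5,7,3',4'-tetra-O-benzyl-(−)-epicatechin
Conditions: NBS (1.0 equiv), CH2Cl2, −78 °C to 0 °C
Reagents that add atoms: N-bromosuccinimide, O=C1CCC(=O)N1Br
Why: regioselective electrophilic bromination at C8, which blocks this position so that unit B can later react only through C6.

Step 7
Reactants: 8 8-bromo-5,7,3',4'-tetra-O-benzyl-(−)-epicatechin
Product: 9 8-bromo-4β-(2-ethoxyethoxy)-5,7,3',4'-tetra-O-benzyl-(−)-epicatechin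
Conditions: DDQ (2 equiv), 2-ethoxyethanol (5 equiv), CH2Cl2, rt
Reagents that add atoms: 2-ethoxyethanol, CCOCCO
Why: DDQ benzylic oxidation at C4 with alcohol capture trans to the 3-OH (4β), the standard entry to C4-activated flavan-3-ols.

Step 8
Reactants: 9 8-bromo-4β-(2-ethoxyethoxy)-5,7,3',4'-tetra-O-benzyl-(−)-epicatechin
Product: 10 8-bromo-4β-[(2,6-dimethylphenyl)sulfanyl]-5,7,3',4'-tetra-O-benzyl-(−)-epicatechin
Conditions: 2,6-dimethylbenzenethiol (3 equiv), BF3·OEt2 (1.2 equiv), CH2Cl2, −78 °C to −20 °C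
Reagents that add atoms: 2,6-dimethylbenzenethiol, Sc1c(C)cccc1C
Why: Lewis-acid ionisation of the C4 ether and capture by the thiol trans to the 3-OH gives the 4β aryl sulfide, which is inert to hard Lewis acids but answers to thiophiles, making the two later C4 activations orthogonal.

Step 9
Reactants: 10 8-bromo-4β-[(2,6-dimethylphenyl)sulfanyl]-5,7,3',4'-tetra-O-benzyl-(−)-epicatechin
Product: 11 3-O-acetyl-8-bromo-4β-[(2,6-dimethylphenyl)sulfanyl]-5,7,3',4'-tetra-O-benzyl-(−)-epicatechin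
Conditions: Ac2O, pyridine, DMAP (cat.), rt
Reagents that add atoms: acetic anhydride, CC(=O)OC(C)=O
Why: acylation of the 3-OH, which removes a free hydroxyl from the acid-mediated steps and provides a participating group for step 12.

Step 10
Reactants: 5 3-O-acetyl-8-bromo-4β-(2-ethoxyethoxy)-5,7,3',4'-tetra-O-benzyl-(+)-catechin; 11 3-O-acetyl-8-bromo-4β-[(2,6-dimethylphenyl)sulfanyl]-5,7,3',4'-tetra-O-benzyl-(−)-epicatechin
Product: 12 A–B dimer [unit A (3-OAc, 8-Br, benzylated catechin)-(4α→6)-unit B (3-OAc, 8-Br, 4β-arylsulfanyl, benzylated epicatechin)]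
Conditions: 11 (2.5 equiv), BF3·OEt2 (1.5 equiv), 4 Å MS, CH2Cl2, −78 °C to −30 °C
Reagents that add atoms: none
Why: Friedel–Crafts-type interflavan coupling in which BF3 ionises only the C4 ether of 5, the β-oriented 3-acetate shields the β-face by participation, and C6 of 11 (C8 being bromine-capped) attacks from the α-face to set the 4α (3,4-trans) centre.

Step 11
Reactants: 13 2,4,6-trihydroxybenzaldehyde
Product: 14 4-(benzyloxy)-2,6-dihydroxybenzaldehyde
Conditions: BnBr (1.0 equiv), K2CO3 (1.0 equiv), DMF, 0 °C to rt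
Reagents that add atoms: benzyl bromide, BrCc1ccccc1
Why: the 4-OH, para to the formyl group and outside the hydrogen-bond chelate, is the most acidic phenol, so mono-alkylation should occur there and keep the molecule symmetric.

Step 12
Reactants: 12 A–B dimer; 14 4-(benzyloxy)-2,6-dihydroxybenzaldehyde
Product: 15 A–B dimer carrying at C4β of unit B a 6-(benzyloxy)-3-formyl-2,4-dihydroxyphenyl group
Conditions: 14 (3 equiv), AgOTf (1.5 equiv), 4 Å MS, CH2Cl2–MeCN, −40 °C to 0 °C
Reagents that add atoms: none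
Why: the thiophilic silver cation ionises the C4–S bond of unit B and the cation, shielded on the α-face by the 3-acetate, is attacked from the β-face by ring carbon C3 of 14 (Friedel–Crafts alkylation), whose two free positions are equivalent by symmetry, so one constitution and the 4β centre result.

Step 13
Reactants: 15 A–B dimer with the 6-(benzyloxy)-3-formyl-2,4-dihydroxyphenyl group
Product: 16 A–B dimer carrying at C4β of unit B a 4,6-bis(benzyloxy)-3-formyl-2-hydroxyphenyl group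
Conditions: BnBr (1.05 equiv), K2CO3 (1.1 equiv), DMF, 0 °C to rt
Reagents that add atoms: benzyl bromide, BrCc1ccccc1
Why: of the two phenols ortho to the formyl group, the one flanked by the bulky flavan-4-yl substituent is shielded, so one equivalent of benzyl bromide should alkylate the exposed one and leave the other locked in the aldehyde chelate.

Step 14
Reactants: 17 3,4-bis(benzyloxy)benzaldehyde
Product: 18 1,2-bis(benzyloxy)-4-ethynylbenzene
Conditions: dimethyl (1-diazo-2-oxopropyl)phosphonate, K2CO3, MeOH, rt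
Reagents that add atoms: dimethyl (1-diazo-2-oxopropyl)phosphonate, CC(=O)C(=[N+]=[N-])P(=O)(OC)OC
Why: Seyferth–Gilbert homologation in the Ohira–Bestmann variant converts the aryl aldehyde into the terminal alkyne under mild base.

Step 15
Reactants: 18 1,2-bis(benzyloxy)-4-ethynylbenzene
Product: 19 (Z)-2-[3,4-bis(benzyloxy)phenyl]ethenyl acetate
Conditions: AcOH (1.5 equiv), Ru(η3-2-methylallyl)2(dppb) (2 mol %), toluene, 50 °C
Reagents that add atoms: acetic acid, CC(=O)O
Why: ruthenium-catalysed anti-Markovnikov addition of a carboxylic acid to a terminal alkyne through a ruthenium vinylidene, in which acetate attacks the vinylidene α-carbon and protonolysis should deliver the Z-enol ester.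

Step 16
Reactants: 16 A–B dimer with the 4,6-bis(benzyloxy)-3-formyl-2-hydroxyphenyl group; 19 (Z)-2-[3,4-bis(benzyloxy)phenyl]ethenyl acetate
Product: 22 A–B–C trimer carrying the new pyran ring of unit C (3-O-acetyl-4-methoxy-5,7,3',4'-tetra-O-benzylepicatechin unit bonded through C8 to C4β of unit B), via dimethyl acetal 20 (not isolated), via methoxy-o-quinone methide 21 (not isolated)
Conditions: 19 (3 equiv), HC(OMe)3 (3 equiv), TRIP [3,3'-bis(2,4,6-triisopropylphenyl)-1,1'-binaphthyl-2,2'-diyl hydrogen phosphate] (10 mol %; enantiomer chosen for the 2R,3R configuration of unit C), 4 Å MS, toluene–CH2Cl2, −40 °C to −10 °C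
Reagents that add atoms: trimethyl orthoformate, COC(OC)OC
Why: Proposed new method: under the chiral Brønsted acid the orthoformate turns the aldehyde into acetal 20, which loses methanol to the methoxy-substituted o-quinone methide 21 (reacting as its protonated, phosphate-paired oxocarbenium form), and this 1-oxadiene takes up enol acetate 19 in an inverse-electron-demand oxa-[4+2] cycloaddition. The closest known reaction types are the acid-catalysed three-component synthesis of 4-alkoxyflavans from salicylaldehydes, orthoformates and styrenes and the chiral-phosphoric-acid-controlled [4+2] of o-quinone methides with electron-rich alkenes; what is new is the β-acyloxystyrene partner and catalyst control over an already chiral substrate. The pyran ring of unit C is closed by intermolecular [4+2] annulation, the C3–C4 bond forming first (enol carbon onto the methide carbon) and the O1–C2 bond closing the six-membered ring by attack of the phenol oxygen on the benzylic cation. The cis relation of C2 and C3 is carried over from the Z geometry of 19 by suprafacial addition (concerted-asynchronous, or through the acetoxonium ion, whose anti opening by O1 gives the same cis result), while the face of 19 that is attacked, hence (2R,3R), is set by the chiral phosphate counter-anion, the wrong-face adduct being a separable diastereomer; C4 is not controlled and need not be. The step needs two regioselectivities: aryl at C2, secured because the 4-benzyloxyphenyl group stabilises positive charge at C2 far better than the acyloxy group does at C3, and closure through the oxygen next to unit B, secured because the other ortho oxygen was benzylated in step 13.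

Step 17
Reactants: 22 A–B–C trimer (4-methoxy); 7 5,7,3',4'-tetra-O-benzyl-(−)-epicatechin
Product: 23 protected tetramer [unit A-(4α→6)-unit B-(4β→8)-unit C-(4β→8)-unit D; sixteen benzyl ethers, two C8 bromines, 3-acetates on units A, B and C]
Conditions: 7 (3 equiv), TMSOTf (0.3 equiv), CH2Cl2, −78 °C to −40 °C
Reagents that add atoms: none
Why: Lewis-acid ionisation of the C4 methyl ether of unit C and Friedel–Crafts attack by C8 of 7, the most nucleophilic arene position present, trans to the α-oriented participating 3-acetate, which sets the 4β (3,4-trans) centre as in established procyanidin couplings.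

Step 18
Reactants: 23 protected tetramer
Product: 24 hexadeca-O-benzyl-8,8'-dibromo tetramer with four free 3-hydroxyls
Conditions: NaOMe, MeOH–THF, 40 °C
Reagents that add atoms: none
Why: Zemplén-type transesterification removes the three secondary acetates while benzyl ethers, aryl bromides and interflavan bonds are stable to methoxide.

Step 19
Reactants: 24 hexadeca-O-benzyl-8,8'-dibromo tetramer
Product: 25 CNP0228086.1
Conditions: H2 (1 atm), Pd(OH)2/C, THF–MeOH–H2O, rt
Reagents that add atoms: none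
Why: catalytic hydrogenolysis should cleave the sixteen benzyl ethers and both aryl C–Br bonds under neutral conditions that leave the interflavan bonds and all twelve stereocentres untouched.

**Compound list**

1 | (+)-catechin, (2R,3S) | Oc1cc(O)c2c(c1)O[C@H](c1ccc(O)c(O)c1)[C@@H](O)C2 | starting material
2 | 5,7,3',4'-tetra-O-benzyl-(+)-catechin | O(Cc3ccccc3)c1cc(OCc3ccccc3)c2c(c1)O[C@H](c1ccc(OCc3ccccc3)c(OCc3ccccc3)c1)[C@@H](O)C2 | intermediate
3 | 8-bromo-5,7,3',4'-tetra-O-benzyl-(+)-catechin | O(Cc3ccccc3)c1cc(OCc3ccccc3)c2c(c1Br)O[C@H](c1ccc(OCc3ccccc3)c(OCc3ccccc3)c1)[C@@H](O)C2 | intermediate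
4 | 8-bromo-4β-(2-ethoxyethoxy)-5,7,3',4'-tetra-O-benzyl-(+)-catechin | O(Cc3ccccc3)c1cc(OCc3ccccc3)c2c(c1Br)O[C@H](c1ccc(OCc3ccccc3)c(OCc3ccccc3)c1)[C@@H](O)[C@H]2OCCOCC | intermediate
5 | 3-O-acetyl-8-bromo-4β-(2-ethoxyethoxy)-5,7,3',4'-tetra-O-benzyl-(+)-catechin (unit A electrophile) | O(Cc3ccccc3)c1cc(OCc3ccccc3)c2c(c1Br)O[C@H](c1ccc(OCc3ccccc3)c(OCc3ccccc3)c1)[C@@H](OC(C)=O)[C@H]2OCCOCC | intermediate
6 | (−)-epicatechin, (2R,3R) | Oc1cc(O)c2c(c1)O[C@H](c1ccc(O)c(O)c1)[C@H](O)C2 | starting material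
7 | 5,7,3',4'-tetra-O-benzyl-(−)-epicatechin (also the unit D nucleophile) | O(Cc3ccccc3)c1cc(OCc3ccccc3)c2c(c1)O[C@H](c1ccc(OCc3ccccc3)c(OCc3ccccc3)c1)[C@H](O)C2 | intermediate
8 | 8-bromo-5,7,3',4'-tetra-O-benzyl-(−)-epicatechin | O(Cc3ccccc3)c1cc(OCc3ccccc3)c2c(c1Br)O[C@H](c1ccc(OCc3ccccc3)c(OCc3ccccc3)c1)[C@H](O)C2 | intermediate
9 | 8-bromo-4β-(2-ethoxyethoxy)-5,7,3',4'-tetra-O-benzyl-(−)-epicatechin | O(Cc3ccccc3)c1cc(OCc3ccccc3)c2c(c1Br)O[C@H](c1ccc(OCc3ccccc3)c(OCc3ccccc3)c1)[C@H](O)[C@H]2OCCOCC | intermediate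
10 | 8-bromo-4β-[(2,6-dimethylphenyl)sulfanyl]-5,7,3',4'-tetra-O-benzyl-(−)-epicatechin | O(Cc3ccccc3)c1cc(OCc3ccccc3)c2c(c1Br)O[C@H](c1ccc(OCc3ccccc3)c(OCc3ccccc3)c1)[C@H](O)[C@H]2Sc1c(C)cccc1C | intermediate
11 | 3-O-acetyl-8-bromo-4β-[(2,6-dimethylphenyl)sulfanyl]-5,7,3',4'-tetra-O-benzyl-(−)-epicatechin (unit B) | O(Cc3ccccc3)c1cc(OCc3ccccc3)c2c(c1Br)O[C@H](c1ccc(OCc3ccccc3)c(OCc3ccccc3)c1)[C@H](OC(C)=O)[C@H]2Sc1c(C)cccc1C | intermediate
12 | A–B dimer: 3-O-acetyl-8-bromo-tetra-O-benzylcatechin-(4α→6)-[3-O-acetyl-8-bromo-4β-(2,6-dimethylphenylsulfanyl)-tetra-O-benzylepicatechin] | O(Cc3ccccc3)c1cc(OCc3ccccc3)c2c(c1Br)O[C@H](c1ccc(OCc3ccccc3)c(OCc3ccccc3)c1)[C@@H](OC(C)=O)[C@@H]2c1c(OCc3ccccc3)c(Br)c2c(c1OCc3ccccc3)[C@H](Sc1c(C)cccc1C)[C@@H](OC(C)=O)[C@@H](c1ccc(OCc3ccccc3)c(OCc3ccccc3)c1)O2 | intermediate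
13 | 2,4,6-trihydroxybenzaldehyde | O=Cc1c(O)cc(O)cc1O | starting material
14 | 4-(benzyloxy)-2,6-dihydroxybenzaldehyde | O=Cc1c(O)cc(OCc2ccccc2)cc1O | intermediate
15 | A–B dimer with a 6-(benzyloxy)-3-formyl-2,4-dihydroxyphenyl group at C4β of unit B | O(Cc3ccccc3)c1cc(OCc3ccccc3)c2c(c1Br)O[C@H](c1ccc(OCc3ccccc3)c(OCc3ccccc3)c1)[C@@H](OC(C)=O)[C@@H]2c1c(OCc3ccccc3)c(Br)c2c(c1OCc3ccccc3)[C@H](c1c(OCc3ccccc3)cc(O)c(C=O)c1O)[C@@H](OC(C)=O)[C@@H](c1ccc(OCc3ccccc3)c(OCc3ccccc3)c1)O2 | intermediate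
16 | A–B dimer with a 4,6-bis(benzyloxy)-3-formyl-2-hydroxyphenyl group at C4β of unit B | O(Cc3ccccc3)c1cc(OCc3ccccc3)c2c(c1Br)O[C@H](c1ccc(OCc3ccccc3)c(OCc3ccccc3)c1)[C@@H](OC(C)=O)[C@@H]2c1c(OCc3ccccc3)c(Br)c2c(c1OCc3ccccc3)[C@H](c1c(OCc3ccccc3)cc(OCc3ccccc3)c(C=O)c1O)[C@@H](OC(C)=O)[C@@H](c1ccc(OCc3ccccc3)c(OCc3ccccc3)c1)O2 | intermediate
17 | 3,4-bis(benzyloxy)benzaldehyde | O=Cc1ccc(OCc2ccccc2)c(OCc2ccccc2)c1 | starting material
18 | 1,2-bis(benzyloxy)-4-ethynylbenzene | C#Cc1ccc(OCc2ccccc2)c(OCc2ccccc2)c1 | intermediate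
19 | (Z)-2-[3,4-bis(benzyloxy)phenyl]ethenyl acetate | CC(=O)O/C=C\c1ccc(OCc2ccccc2)c(OCc2ccccc2)c1 | intermediate
20 | dimethyl acetal of 16 | O(Cc3ccccc3)c1cc(OCc3ccccc3)c2c(c1Br)O[C@H](c1ccc(OCc3ccccc3)c(OCc3ccccc3)c1)[C@@H](OC(C)=O)[C@@H]2c1c(OCc3ccccc3)c(Br)c2c(c1OCc3ccccc3)[C@H](c1c(OCc3ccccc3)cc(OCc3ccccc3)c(C(OC)OC)c1O)[C@@H](OC(C)=O)[C@@H](c1ccc(OCc3ccccc3)c(OCc3ccccc3)c1)O2 | intermediate
21 | methoxy-o-quinone methide: 3,5-bis(benzyloxy)-6-(methoxymethylidene)cyclohexa-2,4-dien-1-one bonded through C2 to C4β of unit B of the A–B dimer | O(Cc3ccccc3)c1cc(OCc3ccccc3)c2c(c1Br)O[C@H](c1ccc(OCc3ccccc3)c(OCc3ccccc3)c1)[C@@H](OC(C)=O)[C@@H]2c1c(OCc3ccccc3)c(Br)c2c(c1OCc3ccccc3)[C@H](C1=C(OCc3ccccc3)C=C(OCc3ccccc3)C(=COC)C1=O)[C@@H](OC(C)=O)[C@@H](c1ccc(OCc3ccccc3)c(OCc3ccccc3)c1)O2 | intermediate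
22 | A–B–C trimer: A–B dimer bonded 4β→8 to a (2R,3R)-3-O-acetyl-4-methoxy-5,7,3',4'-tetra-O-benzylflavan unit C (2,3-cis; both C4 epimers of unit C) | O(Cc3ccccc3)c1cc(OCc3ccccc3)c2c(c1Br)O[C@H](c1ccc(OCc3ccccc3)c(OCc3ccccc3)c1)[C@@H](OC(C)=O)[C@@H]2c1c(OCc3ccccc3)c(Br)c2c(c1OCc3ccccc3)[C@H](c1c(OCc4ccccc4)cc(OCc4ccccc4)c3c1O[C@H](c1ccc(OCc4ccccc4)c(OCc4ccccc4)c1)[C@H](OC(C)=O)C3OC)[C@@H](OC(C)=O)[C@@H](c1ccc(OCc3ccccc3)c(OCc3ccccc3)c1)O2 | intermediate
23 | protected tetramer: the target as hexadeca-O-benzyl ether, 8-bromo on units A and B, 3-O-acetyl on units A, B and C | O(Cc3ccccc3)c1cc(OCc3ccccc3)c2c(c1Br)O[C@H](c1ccc(OCc3ccccc3)c(OCc3ccccc3)c1)[C@@H](OC(C)=O)[C@@H]2c1c(OCc3ccccc3)c(Br)c2c(c1OCc3ccccc3)[C@H](c1c(OCc4ccccc4)cc(OCc4ccccc4)c3c1O[C@H](c1ccc(OCc4ccccc4)c(OCc4ccccc4)c1)[C@H](OC(C)=O)[C@H]3c1c(OCc5ccccc5)cc(OCc5ccccc5)c3c1O[C@H](c1ccc(OCc5ccccc5)c(OCc5ccccc5)c1)[C@H](O)C3)[C@@H](OC(C)=O)[C@@H](c1ccc(OCc3ccccc3)c(OCc3ccccc3)c1)O2 | intermediate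
24 | hexadeca-O-benzyl-8,8'-dibromo tetramer with four free 3-hydroxyls | O(Cc3ccccc3)c1cc(OCc3ccccc3)c2c(c1Br)O[C@H](c1ccc(OCc3ccccc3)c(OCc3ccccc3)c1)[C@@H](O)[C@@H]2c1c(OCc3ccccc3)c(Br)c2c(c1OCc3ccccc3)[C@H](c1c(OCc4ccccc4)cc(OCc4ccccc4)c3c1O[C@H](c1ccc(OCc4ccccc4)c(OCc4ccccc4)c1)[C@H](O)[C@H]3c1c(OCc5ccccc5)cc(OCc5ccccc5)c3c1O[C@H](c1ccc(OCc5ccccc5)c(OCc5ccccc5)c1)[C@H](O)C3)[C@@H](O)[C@@H](c1ccc(OCc3ccccc3)c(OCc3ccccc3)c1)O2 | intermediate
25 | CNP0228086.1 | Oc1cc(O)c2c(c1)O[C@H](c1ccc(O)c(O)c1)[C@@H](O)[C@@H]2c1c(O)cc2c(c1O)[C@H](c1c(O)cc(O)c3c1O[C@H](c1ccc(O)c(O)c1)[C@H](O)[C@H]3c1c(O)cc(O)c3c1O[C@H](c1ccc(O)c(O)c1)[C@H](O)C3)[C@@H](O)[C@@H](c1ccc(O)c(O)c1)O2 | target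

**Totals**

Total step count: 19.
Longest linear sequence: 12 steps (steps 5, 6, 7, 8, 9, 10, 12, 13, 16, 17, 18, 19, from (−)-epicatechin).

**Steps most likely to fail, with fallbacks**

1. Step 16 (the proposed new method). Three processes may defeat it. The trialkoxy-stabilised oxocarbenium may be too unreactive toward the weakly nucleophilic enol acetate, so that self-condensation through the free ring-A position of unit C takes over. Bond rotation in a long-lived benzylic cation may erase the Z relationship and give the 2,3-trans unit. The catalyst may discriminate poorly between the two faces of the alkene. The fallback uses only known chemistry, sets out from 7 and 12, and comes back to the route at 23. 7 is oxidised at C4 (DDQ, 2-ethoxyethanol, CH2Cl2) to 4β-(2-ethoxyethoxy)-5,7,3',4'-tetra-O-benzylepicatechin F1, which is acetylated (Ac2O, pyridine) to its 3-O-acetate F2. TMSOTf-catalysed condensation of F2 with an excess of 7 at −78 °C gives the dimer 3-O-acetyl-tetra-O-benzylepicatechin-(4β→8)-tetra-O-benzylepicatechin F3. AgOTf-promoted coupling of 12 with F3, through C8 of its upper unit, then gives 23. This fallback takes the pyran ring of unit C from epicatechin instead of closing it late.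

2. Step 10. Attack at C6 of 11 may be too slow, because this position is deactivated by the bromine and crowded by the neighbouring 4β-arylsulfanyl group; the cation from 5 would then be consumed by self-condensation through C6 of another molecule of 5 or by elimination. The fallback sets out from 8 and 5 and comes back at 15. 8 is acetylated to 3-O-acetyl-8-bromo-5,7,3',4'-tetra-O-benzylepicatechin F4, which has no C4 substituent and is used in excess as the C6 nucleophile toward 5 (BF3·OEt2, −78 °C) to give the 4α→6 dimer F5. Late DDQ/2-ethoxyethanol oxidation at C4 of unit B, the only benzylic CH2 of F5, then installs the leaving group and gives the 4β-(2-ethoxyethoxy) dimer F6. BF3·OEt2-mediated coupling of F6 with 14 gives 15.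

3. Step 12. C-alkylation of the formyl-deactivated phenol ring may be too slow, so that O-alkylation of the phenol or acid-induced cleavage of the A–B bond by the liberated triflic acid competes. The fallback sets out from 12 and comes back at 16, bypassing 15 and step 13. 12 is coupled (AgOTf, CH2Cl2, −40 °C) with the far more nucleophilic 3,5-bis(benzyloxy)phenol (Oc1cc(OCc2ccccc2)cc(OCc2ccccc2)c1) at a carbon ortho to its hydroxyl, giving the 4,6-bis(benzyloxy)-2-hydroxyphenyl adduct F7; attack para to the hydroxyl would give a regioisomer that has to be separated. Magnesium-phenoxide-directed ortho-formylation (MgCl2, Et3N, paraformaldehyde, MeCN, reflux) then places the formyl group at the only free position ortho to the hydroxyl and gives 16.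

**Further compounds**

F1 | step 16 | 4β-(2-ethoxyethoxy)-5,7,3',4'-tetra-O-benzyl-(−)-epicatechin | O(Cc3ccccc3)c1cc(OCc3ccccc3)c2c(c1)O[C@H](c1ccc(OCc3ccccc3)c(OCc3ccccc3)c1)[C@H](O)[C@H]2OCCOCC
F2 | step 16 | 3-O-acetyl-4β-(2-ethoxyethoxy)-5,7,3',4'-tetra-O-benzyl-(−)-epicatechin | O(Cc3ccccc3)c1cc(OCc3ccccc3)c2c(c1)O[C@H](c1ccc(OCc3ccccc3)c(OCc3ccccc3)c1)[C@H](OC(C)=O)[C@H]2OCCOCC
F3 | step 16 | 3-O-acetyl-tetra-O-benzylepicatechin-(4β→8)-tetra-O-benzylepicatechin | O(Cc3ccccc3)c1cc(OCc3ccccc3)c2c(c1)O[C@H](c1ccc(OCc3ccccc3)c(OCc3ccccc3)c1)[C@H](OC(C)=O)[C@H]2c1c(OCc5ccccc5)cc(OCc5ccccc5)c3c1O[C@H](c1ccc(OCc5ccccc5)c(OCc5ccccc5)c1)[C@H](O)C3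
F4 | step 10 | 3-O-acetyl-8-bromo-5,7,3',4'-tetra-O-benzyl-(−)-epicatechin | O(Cc3ccccc3)c1cc(OCc3ccccc3)c2c(c1Br)O[C@H](c1ccc(OCc3ccccc3)c(OCc3ccccc3)c1)[C@H](OC(C)=O)C2
F5 | step 10 | 3-O-acetyl-8-bromo-tetra-O-benzylcatechin-(4α→6)-[3-O-acetyl-8-bromo-tetra-O-benzylepicatechin] | O(Cc3ccccc3)c1cc(OCc3ccccc3)c2c(c1Br)O[C@H](c1ccc(OCc3ccccc3)c(OCc3ccccc3)c1)[C@@H](OC(C)=O)[C@@H]2c1c(OCc3ccccc3)c(Br)c2c(c1OCc3ccccc3)C[C@@H](OC(C)=O)[C@@H](c1ccc(OCc3ccccc3)c(OCc3ccccc3)c1)O2
F6 | step 10 | 3-O-acetyl-8-bromo-tetra-O-benzylcatechin-(4α→6)-[3-O-acetyl-8-bromo-4β-(2-ethoxyethoxy)-tetra-O-benzylepicatechin] | O(Cc3ccccc3)c1cc(OCc3ccccc3)c2c(c1Br)O[C@H](c1ccc(OCc3ccccc3)c(OCc3ccccc3)c1)[C@@H](OC(C)=O)[C@@H]2c1c(OCc3ccccc3)c(Br)c2c(c1OCc3ccccc3)[C@H](OCCOCC)[C@@H](OC(C)=O)[C@@H](c1ccc(OCc3ccccc3)c(OCc3ccccc3)c1)O2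
F7 | step 12 | A–B dimer with a 4,6-bis(benzyloxy)-2-hydroxyphenyl group at C4β of unit B | O(Cc3ccccc3)c1cc(OCc3ccccc3)c2c(c1Br)O[C@H](c1ccc(OCc3ccccc3)c(OCc3ccccc3)c1)[C@@H](OC(C)=O)[C@@H]2c1c(OCc3ccccc3)c(Br)c2c(c1OCc3ccccc3)[C@H](c1c(OCc3ccccc3)cc(OCc3ccccc3)cc1O)[C@@H](OC(C)=O)[C@@H](c1ccc(OCc3ccccc3)c(OCc3ccccc3)c1)O2
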